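A fork read at the charge misleads, because its branches move during the run: the first molecules of substrate in birch favour side product B over side product A, at 0.248 s⁻¹ per molecule against 0.21 s⁻¹, yet that branch falls with the substrate.

- cedar: substrate 2.0 mM; partner 1.80 equiv; time 15 s
- birch: substrate 2.0 mM; partner 0.700 equiv; time 15 s

    substrate + partner → target (k1 = 230 M⁻¹ s⁻¹)
    substrate → side product A (k2 = 0.21 s⁻¹)
    2 substrate → side product B (k3 = 62 M⁻¹ s⁻¹)
    partner + target → over-reaction product (k4 = 78 M⁻¹ s⁻¹)
    crystals ⇌ target, rate k5*(cs5 - [target]) while solid is left; crystals form when [target] > cs5 (cs5 = 0.75 mM, k5 = 0.82 s⁻¹)

- a species is counted by the substrate in it: one side product B counts as two
- amounts and yields of target count crystals too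
- two of one species on the left: rate k times its square, two consumed each time
- given per volume of solution although it is solid: crystals
- run time (cedar): 15 s

- which of these there is most of at the end, counted by the substrate in it, cedar (side product A / target / over-reaction product / side product B)
- which of these there is most of at the end, counted by the substrate in it, birch (side product A / target / over-reaction product / side product B)
- how much there is at the end of the one of these that leads, in percent of the substrate charged: cedar
- how much there is at the end of the one of these that leads, in percent of the substrate charged: birch

In cedar the half-lives at the charge, shortest first, are coupling 0.837 s, attack of partner on target 2.47 s, side product A 3.3 s and side product B 4.03 s. In birch coupling takes 2.2 s, and the attack, at 6.3 s, takes longer than either side product. Each of these is shorter than the 15 s run, so the reckoning has the substrate fork early, and the target then faces partner for the rest of the run.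

Follow one molecule of substrate. Per second it has c, the coupling constant times [partner]; a, the constant of side product A; and b, twice the constant of side product B times [substrate]. Its chance on a branch is that branch over c + a + b. Taken at the charge for c, this gives a start share, and the partner is then lowered by half of the amount so coupled, with substrate at half its charge:

cedar: start share 64.4%, midway partner 2.96 mM, chance 67.1%

birch: start share 41.3%, midway partner 0.987 mM, chance 40.5%

This midway share c/(c + a + b) is the coupling chance, the part of the charge expected to reach target at all. Target then falls pseudo-first-order, with partner held at its level after the coupling and after attack on half of the target:

cedar: partner 1.59 mM, target surviving 15.6%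

birch: partner 0.186 mM, target surviving 80.4%

The reckoning puts over-reaction product ahead in cedar, at 56.6%, and side product A ahead in birch, at 37.4%.

The forecast names the same leaders with figures of its own, over-reaction product at 53% for cedar and side product A at 38% for birch, holding for birch that “the coupling slows as partner is used up”.

The simulation gives over-reaction product at 53.7% in cedar and side product A at 40.4% in birch.

At the end of cedar, target and over-reaction product together hold 66.1% of the charge, beside a coupling chance of 67.1%. A neighbour of cedar charged with 3.10 equiv of partner takes the same reckoning: start share 75.7%, midway partner 5.44 mM, chance 78.9%, which is higher than in cedar. At the end of that neighbour, target stands at 1.86% and over-reaction product at 76.7%, together 78.6% of the substrate charged.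

The constants are assumed, and the outcome is calculated.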